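The ash run reads 50.2% bis adduct at 30.0 min and 51.2% at 40.0 min, from a c(reagent) of 0.36 M on a c(substrate) of 0.26 M. So we count reagent: one makes a mono adduct, a second makes bis adduct.

Define the surplus as charged c(reagent) minus charged c(substrate), in percent of c(substrate). For ash it is 38.5%. Balancing substrate and reagent over these species gives, in percent of the substrate charged: bis adduct = surplus + unreacted substrate − unused reagent. Unreacted substrate here means free substrate plus the substrate half of idle adduct.

So ash's last reading puts unreacted substrate less unused reagent at 13 percentage points, a reading with its scatter. But oak reaches 96.1%, so the mono adducts do go on to bis adduct.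

| flask | substrate | reagent | remark | time |
|---|---|---|---|---|
| ash | 0.26 M | 0.36 M | run made earlier |  |
| oak | 0.26 M | 0.60 M | run made earlier |  |
| spring | 0.26 M | 0.260 M |  | 1.0 h |
| autumn | 0.26 M | 0.390 M |  | 1.0 h |
| dusk | 0.26 M | 0.520 M |  | 1.0 h |

- ash (time / min: bis adduct / %, first product / %): 8.00: 34.7, 16.5; 15.0: 44.9, 13.9; 20.0: 48.0, 13.2; 30.0: 50.2, 13.8; 40.0: 51.2, 12.3
- oak (time / min: bis adduct / %, first product / %): 8.00: 67.6, 8.6; 15.0: 83.4, 4.8; 20.0: 88.7, 2.8; 30.0: 94.4, 1.6; 40.0: 96.1, 1.3

(scatter of a reading: 0.5 percentage points)

- a species is counted by the substrate in it: one idle adduct counts as two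
- amounts and yields of first product count idle adduct too
- the earlier runs were read with a standard deviation of 0.5 percentage points
- steps thought possible: reagent + first product -> bis adduct + by-product; first product <-> isomer of the product; substrate + first product <-> idle adduct; substrate + reagent -> other mono adduct + by-product; substrate + reagent -> first product + by-product; reagent + other mono adduct -> bis adduct + by-product
- in an amount of first product, one idle adduct counts as one first product

* bis adduct at the end, in percent of the substrate charged, for each flask in turn (spring, autumn, dusk)

Spring has a surplus of 0%, so its bis adduct is its unreacted substrate less any unused reagent. We put autumn between its surplus, 50.0%, and 62.7%, taking ash's gap as the upper end. For dusk the surplus, charged c(reagent) minus charged c(substrate) over c(substrate), is 100%, and the bis adduct there differs from it by unused reagent less unreacted substrate, which needs a rate.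

The forecast gives 28%, 58% and 87%, its dusk figure resting on a “second-order tail with no excess reagent”. That places dusk 13 points under the surplus.

The flasks give 28.1%, 59.7% and 92.2%.

    reagent + first product → bis adduct + by-product (k = 1.90 M⁻¹ min⁻¹)
    first product ⇌ isomer of the product (K = 1.60, k = 0.900 min⁻¹)
    substrate + first product ⇌ idle adduct, settled at all times (K = 24.0 M⁻¹)
    substrate + reagent → other mono adduct + by-product (k = 0.670 M⁻¹ min⁻¹)
    substrate + reagent → first product + by-product (k = 0.840 M⁻¹ min⁻¹)
    reagent + other mono adduct → bis adduct + by-product (k = 1.30 M⁻¹ min⁻¹)

Dusk stands 5.2 points above the forecast, with 4.2% of its own reagent charge unused at 1.00 h. Dusk's bis adduct lies 7.8 points under its surplus of 100%: unused reagent, 8.35% of the substrate charged, less unreacted substrate, 0.575%. In spring, with reagent at 0%, free substrate of 18.9% plus half of the idle adduct's 18.5% comes to 28.1%, against bis adduct of 28.1%.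

Readings and results come from a simulation on assumed constants; scatter was added.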